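The ten-membered ring is closed last between C3 and C4 (briarane numbering). C3 is the only enolisable carbon of a C2 ketone, because C1 is quaternary, and C4 is the allylic terminus of the C5=C6 olefin, so the ring is an allyl–enolate retron. A Tsuji–Trost macrocyclisation joins the carbanion of a C1 acyl sulfone (C2 ketone, C3 sulfonyl) to the π-allyl generated from a C6 isopropenyl carbinol carbonate. Attack at the unsubstituted terminus C4 forges C3–C4 and moves the double bond to C5=C6 (Z) in one operation. The precursor is acyclic across C3/C4 and already carries the cyclohexane, spiro-epoxide and hydroxy-γ-lactone.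

Key step: step 22

Remark: atoms are labelled C1–C20 as in the briarane skeleton of the target (C1 quaternary with methyl C15; C2, C9, C14 acetoxy carbons; C5=C6 olefin with methyl C16; lactone C7–C8–C17–C19 with methyl C18; epoxide C11–C20).

Step 1
Reactants: 1 tert-butyl (R)-2-hydroxypropanoate
Product: 2 tert-butyl (R)-2-[(trifluoromethylsulfonyl)oxy]propanoate
Conditions: Tf2O, 2,6-lutidine, CH2Cl2, −78 °C
Reagents that add atoms: trifluoromethanesulfonic anhydride (O=S(=O)(OS(=O)(=O)C(F)(F)F)C(F)(F)F)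
Why: O-sulfonylation of the α-hydroxy ester with retention gives a non-racemising leaving group for a clean SN2 step (triflate formation).

Step 2
Reactants: 2 tert-butyl (R)-2-[(trifluoromethylsulfonyl)oxy]propanoate; 3 N-methoxy-N-methyl-2-(triphenyl-λ5-phosphanylidene)acetamide (2.1 equiv)
Product: 5 tert-butyl (S)-4-[methoxy(methyl)amino]-2-methyl-4-oxo-3-(triphenyl-λ5-phosphanylidene)butanoate, via phosphonium triflate 4 (not isolated)
Conditions: CH2Cl2, −78 → 25 °C
Reagents that add atoms: none
Why: C-alkylation of the stabilised ylide by the α-triflyloxy ester proceeds by SN2 with inversion, which sets C17, and the second equivalent of 3 deprotonates the phosphonium salt (ylide alkylation with transylidation).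

Step 3
Reactants: 5 branched ylide; 6 2-(benzyloxy)acetaldehyde
Product: 7 tert-butyl (2R,3E)-5-(benzyloxy)-3-[methoxy(methyl)carbamoyl]-2-methylpent-3-enoate
Conditions: toluene, 100 °C
Reagents that add atoms: none
Why: Wittig olefination with the fully substituted stabilised ylide should place the carbamoyl group trans to CH2OBn (E), the geometry later needed at C7=C8, without touching the C17 centre under these neutral conditions.

Step 4
Reactants: 7 Weinreb amide
Product: 8 tert-butyl (2R,3E)-5-(benzyloxy)-3-formyl-2-methylpent-3-enoate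
Conditions: (i-Bu)2AlH, THF, −78 °C; aqueous potassium sodium tartrate
Reagents that add atoms: none
Why: Hydride addition to the Weinreb amide gives a chelated aluminium hemiaminal that releases the aldehyde only on work-up, and the tert-butyl ester is too hindered to be reduced at −78 °C (Weinreb amide reduction).

Step 5
Reactants: 9 ethyl 8-oxo-1,4-dioxaspiro[4.5]decane-7-carboxylate
Product: 10 ethyl (7S,8S)-8-hydroxy-1,4-dioxaspiro[4.5]decane-7-carboxylate
Conditions: H2 (50 atm), RuCl2[(S)-BINAP] (0.5 mol %), CH2Cl2, 50 °C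
Reagents that add atoms: none
Why: Noyori asymmetric hydrogenation with dynamic kinetic resolution of the configurationally labile β-keto ester sets the carbinol centre C14 (S) by catalyst control, and the adjacent ester-bearing centre is erased in the next step.

Step 6
Reactants: 10 hydroxy ester
Product: 11 ethyl (7R,8S)-8-hydroxy-7-methyl-1,4-dioxaspiro[4.5]decane-7-carboxylate
Conditions: LiN(iPr)2 (2.2 equiv), THF, −78 → −20 °C; CH3I, DMPU, −78 → 0 °C
Reagents that add atoms: iodomethane (CI)
Why: Fráter–Seebach alkylation of the chelated dianion delivers the methyl group anti to the alkoxide, so that C15 ends trans and the ester carbon C2 cis to the C14 oxygen, which sets the quaternary centre C1.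

Step 7
Reactants: 11 methylated hydroxy ester
Product: 12 ethyl (7R,8S)-8-[(tert-butyldimethylsilyl)oxy]-7-methyl-1,4-dioxaspiro[4.5]decane-7-carboxylate
Conditions: TBSOTf, 2,6-lutidine, CH2Cl2, 0 °C
Reagents that add atoms: tert-butyldimethylsilyl triflate (CC(C)(C)[Si](C)(C)OS(=O)(=O)C(F)(F)F)
Why: The silyl triflate silylates the hindered neopentyl-type secondary alcohol and so protects C14–OH through the basic and oxidative steps that follow (silyl ether formation).

Step 8
Reactants: 12 silyl ether ester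
Product: 13 1-[(7R,8S)-8-[(tert-butyldimethylsilyl)oxy]-7-methyl-1,4-dioxaspiro[4.5]decan-7-yl]-2-(phenylsulfonyl)ethan-1-one
Conditions: PhSO2CH3 (3 equiv), n-BuLi (3 equiv), THF, −78 → 25 °C; aqueous NH4Cl
Reagents that add atoms: methyl phenyl sulfone (CS(=O)(=O)c1ccccc1)
Why: Claisen-type acylation of the lithiated sulfone by the non-enolisable ester stops at the β-keto sulfone because the product is at once deprotonated, and the ketal hides the only other electrophile.

Step 9
Reactants: 13 β-keto sulfone ketal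
Product: 14 (3R,4S)-4-[(tert-butyldimethylsilyl)oxy]-3-methyl-3-[2-(phenylsulfonyl)acetyl]cyclohexan-1-one
Conditions: pyridinium p-toluenesulfonate (cat.), acetone/H2O, 55 °C
Reagents that add atoms: water (O)
Why: Acid-catalysed ketal hydrolysis frees the C11 ketone under conditions that a hindered secondary TBS ether survives.

Step 10
Reactants: 14 diketone
Product: 16 (4S,5R)-4-[(tert-butyldimethylsilyl)oxy]-5-methyl-5-[2-(phenylsulfonyl)acetyl]cyclohex-2-en-1-one, via bis(trimethylsilyl) enol ether 15 (not isolated)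
Conditions: LiN(iPr)2 (2.2 equiv), Me3SiCl, THF, −78 °C; then Pd(OAc)2 (1.1 equiv), CH3CN, 25 °C; aqueous NH4Cl
Reagents that add atoms: none
Why: Saegusa–Ito oxidation of the kinetic C11–C12 silyl enol ether can only form the C12=C13 enone because C1 is quaternary, while the sulfonyl ketone is stored as its silyl enol ether and returns on work-up.

Step 11
Reactants: 16 enone; 8 enal
Product: 17 anti aldol adduct (C9 carbinol bonded to C10; E-C7=C8 olefin; tert-butyl ester)
Conditions: LiN(iPr)2 (2.1 equiv), THF, −78 °C (16 added to the base); then 8, −78 °C; AcOH, −78 °C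
Reagents that add atoms: none
Why: Aldol addition of the dianion, in which α′-deprotonation has turned the enone into a cross-conjugated C10 enolate, through a Zimmerman–Traxler chair of this ring-locked E-enolate should give the anti adduct with the aldehyde entering C10 anti to the C2 acyl and C14 silyloxy groups, which sets C10 and C9.

Step 12
Reactants: 17 aldol adduct
Product: 18 saturated C11 ketone
Conditions: H2 (1 atm), RhCl(PPh3)3 (10 mol %), benzene, 25 °C
Reagents that add atoms: none
Why: Homogeneous hydrogenation with RhCl(PPh3)3 saturates the cis-disubstituted enone olefin and spares the hindered trisubstituted C7=C8 olefin and the benzyl ether.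

Step 13
Reactants: 18 allylic alcohol
Product: 19 C7–C8 epoxy alcohol
Conditions: VO(acac)2 (5 mol %), t-BuOOH, CH2Cl2, 0 → 25 °C
Reagents that add atoms: tert-butyl hydroperoxide (CC(C)(C)OO)
Why: Hydroxyl-directed epoxidation through a vanadium alkoxide delivers oxygen syn to the C9 hydroxyl from the rotamer in which H9, not C10, eclipses the geminal C17 branch (A(1,2) strain), which sets C8 and the epoxide face at C7 relative to C9 (erythro) and should override the allylic C17 centre.

Step 14
Reactants: 19 epoxy alcohol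
Product: 20 β-hydroxy-γ-lactone diol (C8 and C9 hydroxyls free)
Conditions: CF3CO2H, CH2Cl2, 0 °C
Reagents that add atoms: none
Why: Acid removes the tert-butyl group and the carboxyl opens the epoxide at C7 with inversion in the only strain-free mode (γ-lactone, epoxy-acid lactonisation), which fixes C7 and leaves the tertiary C8 alcohol.

Step 15
Reactants: 20 lactone diol
Product: 21 C8,C9-bis(triethylsilyl) ether
Conditions: Et3SiOTf (3 equiv), 2,6-lutidine, CH2Cl2, −78 → 0 °C
Reagents that add atoms: triethylsilyl triflate (CC[Si](CC)(CC)OS(=O)(=O)C(F)(F)F)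
Why: The reactive silyl triflate caps the secondary C9 and tertiary C8 alcohols, which would otherwise attack the π-allyl intermediate of the key step or be acylated before it (silyl ether formation).

Step 16
Reactants: 21 C11 ketone
Product: 22 C11 exocyclic methylene compound
Conditions: Zn, CH2Br2, TiCl4, THF/CH2Cl2, 0 → 25 °C
Reagents that add atoms: dibromomethane (BrCBr)
Why: Takai–Lombardo methylenation converts the C11 ketone to the exocyclic olefin under non-basic conditions that do not epimerise C10 or touch the lactone, the sulfonyl ketone being enolised and shielded by the quaternary C1.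

Step 17
Reactants: 22 exocyclic olefin
Product: 23 C11–C20 spiro-epoxide
Conditions: m-CPBA, NaHCO3, CH2Cl2, 0 °C
Reagents that add atoms: 3-chloroperbenzoic acid (OOC(=O)c1cccc(Cl)c1)
Why: Prilezhaev epoxidation of the only olefin from the face anti to the axial C15 methyl group on C1 (equatorial attack on the methylenecyclohexane) should set C11 with the oxygen cis to H10.

Step 18
Reactants: 23 benzyl ether
Product: 24 C6 primary alcohol
Conditions: H2 (1 atm), Pd(OH)2 on carbon, EtOAc, 25 °C
Reagents that add atoms: none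
Why: Hydrogenolysis removes the benzyl ether now that no olefin is left, the non-benzylic epoxide, the sulfone and the silyl ethers being inert.

Step 19
Reactants: 24 primary alcohol
Product: 25 C6 aldehyde
Conditions: Dess–Martin periodinane, NaHCO3, CH2Cl2, 25 °C
Reagents that add atoms: none
Why: Dess–Martin oxidation of the single free alcohol under buffered conditions gives the α-oxygenated aldehyde without epimerisation at C7.

Step 20
Reactants: 25 aldehyde
Product: 26 C6 isopropenyl carbinol (both C6 epimers)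
Conditions: CH2=C(CH3)MgBr, CeCl3, THF, −78 °C; aqueous NH4Cl
Reagents that add atoms: isopropenylmagnesium bromide (CC(=C)[Mg]Br)
Why: The weakly basic organocerium reagent adds to the aldehyde much faster than to the lactone (1,2-addition), and the configuration of the new C6 carbinol is irrelevant because C6 becomes sp2 in the key step.

Step 21
Reactants: 26 allylic alcohol
Product: 27 C6 allylic methyl carbonate
Conditions: ClCO2CH3, pyridine, DMAP (cat.), CH2Cl2, 0 °C
Reagents that add atoms: methyl chloroformate (COC(=O)Cl)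
Why: Pyridine-mediated acylation of the secondary allylic alcohol with the chloroformate gives the carbonate that zerovalent palladium can ionise, pyridine being too weak a base to acylate the sulfonyl ketone.

Step 22
Reactants: 27 allylic carbonate
Product: 28 ten-membered C3-sulfonyl C2 ketone (5Z; both C3 epimers)
Conditions: Pd2(dba)3·CHCl3 (5 mol %), Ph2PCH2CH2PPh2 (15 mol %), THF, 65 °C, slow addition to 0.002 M
Reagents that add atoms: none
Why: Zerovalent palladium ionises the allylic methyl carbonate with loss of CO2, and the methoxide set free deprotonates the β-keto sulfone at C3, so the soft carbanion and the 2-methyl π-allyl (C4–C5–C6) arise under neutral conditions and combine by outer-sphere attack at C4. The closest known reaction type is the palladium-catalysed allylic alkylation macrocyclisation of sulfone-stabilised carbanions used for medium and large carbocycles. The ten-membered carbocycle closes at the distal allyl terminus C4 (10-endo mode, olefin inside the ring) and not at C6 (8-exo, exocyclic isopropenyl). The only new stereocentre, C3, is uncontrolled and is erased on desulfonylation, while the C6 carbinol centre becomes sp2. The step needs C-attack at C4 and the Z olefin: the stabilised carbanion prefers the unhindered CH2 terminus, O-allylation is reversible under palladium, and syn and anti π-allyl isomers equilibrate through the C6-bound σ-allyl, so that the anti isomer, favoured by the 2-methyl group and the only one whose tether reaches C4 without an E-cyclodecene, should close.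

Step 23
Reactants: 28 macrocyclic sulfone
Product: 29 ten-membered C2 ketone
Conditions: SmI2 (4 equiv), THF/CH3OH, −78 °C
Reagents that add atoms: none
Why: Reductive desulfonylation by two single-electron transfers from SmI2 cleaves the C3–S bond α to the ketone and protonation of the samarium enolate leaves the C3 methylene, with lactone, epoxide and silyl ethers inert.

Step 24
Reactants: 29 tris-silyl ether
Product: 30 C8,C9,C14-triol C2 ketone
Conditions: HF·pyridine, pyridine, THF, 0 → 25 °C
Reagents that add atoms: none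
Why: Fluoride cleaves the three silyl ethers under pyridine-buffered conditions mild enough for the spiro-epoxide and the β-hydroxy lactone (desilylation).

Step 25
Reactants: 30 β-hydroxy ketone
Product: 31 C2,C8,C9,C14-tetraol
Conditions: Et2BOMe, THF/CH3OH (4:1), −78 °C; NaBH4; then CH3OH/AcOH, evaporation
Reagents that add atoms: none
Why: Narasaka–Prasad reduction, in which the boron chelate between the C14 hydroxyl and the C2 ketone directs external hydride, should give the 1,3-syn diol and so set C2.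

Step 26
Reactants: 31 tetraol
Product: 32 target
Conditions: Ac2O, pyridine, DMAP (cat.), CH2Cl2, 25 °C
Reagents that add atoms: acetic anhydride (CC(=O)OC(C)=O)
Why: DMAP-catalysed acetylation esterifies the three secondary alcohols at C2, C9 and C14 and should leave the hindered tertiary C8 alcohol free.

Compound list
1 | tert-butyl (R)-2-hydroxypropanoate | C[C@@H](O)C(=O)OC(C)(C)C | starting material
2 | tert-butyl (R)-2-[(trifluoromethylsulfonyl)oxy]propanoate | C[C@@H](OS(=O)(=O)C(F)(F)F)C(=O)OC(C)(C)C | intermediate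
3 | N-methoxy-N-methyl-2-(triphenyl-λ5-phosphanylidene)acetamide | CON(C)C(=O)C=P(c1ccccc1)(c1ccccc1)c1ccccc1 | starting material
4 | phosphonium triflate from C-alkylation of 3 by 2 (C17 inverted, S; phosphorus-bearing carbon unassigned) | CON(C)C(=O)C([C@@H](C)C(=O)OC(C)(C)C)[P+](c1ccccc1)(c1ccccc1)c1ccccc1.[O-]S(=O)(=O)C(F)(F)F | intermediate (not isolated)
5 | tert-butyl (S)-4-[methoxy(methyl)amino]-2-methyl-4-oxo-3-(triphenyl-λ5-phosphanylidene)butanoate | CON(C)C(=O)C([C@@H](C)C(=O)OC(C)(C)C)=P(c1ccccc1)(c1ccccc1)c1ccccc1 | intermediate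
6 | 2-(benzyloxy)acetaldehyde | O=CCOCc1ccccc1 | starting material
7 | tert-butyl (2R,3E)-5-(benzyloxy)-3-[methoxy(methyl)carbamoyl]-2-methylpent-3-enoate | CON(C)C(=O)/C(=C/COCc1ccccc1)[C@@H](C)C(=O)OC(C)(C)C | intermediate
8 | tert-butyl (2R,3E)-5-(benzyloxy)-3-formyl-2-methylpent-3-enoate | O=C/C(=C/COCc1ccccc1)[C@@H](C)C(=O)OC(C)(C)C | intermediate
9 | ethyl 8-oxo-1,4-dioxaspiro[4.5]decane-7-carboxylate (racemic) | CCOC(=O)C1CC2(CCC1=O)OCCO2 | starting material
10 | ethyl (7S,8S)-8-hydroxy-1,4-dioxaspiro[4.5]decane-7-carboxylate | O[C@H]1CCC2(OCCO2)C[C@@H]1C(=O)OCC | intermediate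
11 | ethyl (7R,8S)-8-hydroxy-7-methyl-1,4-dioxaspiro[4.5]decane-7-carboxylate | O[C@H]1CCC2(OCCO2)C[C@@]1(C)C(=O)OCC | intermediate
12 | ethyl (7R,8S)-8-[(tert-butyldimethylsilyl)oxy]-7-methyl-1,4-dioxaspiro[4.5]decane-7-carboxylate | CC(C)(C)[Si](C)(C)O[C@H]1CCC2(OCCO2)C[C@@]1(C)C(=O)OCC | intermediate
13 | 1-[(7R,8S)-8-[(tert-butyldimethylsilyl)oxy]-7-methyl-1,4-dioxaspiro[4.5]decan-7-yl]-2-(phenylsulfonyl)ethan-1-one | CC(C)(C)[Si](C)(C)O[C@H]1CCC2(OCCO2)C[C@@]1(C)C(=O)CS(=O)(=O)c1ccccc1 | intermediate
14 | (3R,4S)-4-[(tert-butyldimethylsilyl)oxy]-3-methyl-3-[2-(phenylsulfonyl)acetyl]cyclohexan-1-one | CC(C)(C)[Si](C)(C)O[C@H]1CCC(=O)C[C@@]1(C)C(=O)CS(=O)(=O)c1ccccc1 | intermediate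
15 | bis(trimethylsilyl) enol ether of 14 (C11=C12 and C2=C3 enol ethers) | CC(C)(C)[Si](C)(C)O[C@H]1CC=C(O[Si](C)(C)C)C[C@@]1(C)C(O[Si](C)(C)C)=CS(=O)(=O)c1ccccc1 | intermediate (not isolated)
16 | (4S,5R)-4-[(tert-butyldimethylsilyl)oxy]-5-methyl-5-[2-(phenylsulfonyl)acetyl]cyclohex-2-en-1-one | CC(C)(C)[Si](C)(C)O[C@H]1C=CC(=O)C[C@@]1(C)C(=O)CS(=O)(=O)c1ccccc1 | intermediate
17 | anti aldol adduct of 16 and 8: C9 carbinol on C10 of the cyclohexenone, E-C7=C8 olefin, C6 benzyl ether, C19 tert-butyl ester; C1, C9, C10, C14, C17 as in 32 | CC(C)(C)[Si](C)(C)O[C@H]1C=CC(=O)[C@@H]([C@@]1(C)C(=O)CS(=O)(=O)c1ccccc1)[C@@H](O)/C(=C/COCc1ccccc1)[C@@H](C)C(=O)OC(C)(C)C | intermediate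
18 | 12,13-dihydro derivative of 17 (saturated C11 ketone) | CC(C)(C)[Si](C)(C)O[C@H]1CCC(=O)[C@@H]([C@@]1(C)C(=O)CS(=O)(=O)c1ccccc1)[C@@H](O)/C(=C/COCc1ccccc1)[C@@H](C)C(=O)OC(C)(C)C | intermediate
19 | C7–C8 epoxide of 18 (oxygen syn to the C9 hydroxyl; C8 as in 32, C7 opposite to 32) | CC(C)(C)[Si](C)(C)O[C@H]1CCC(=O)[C@@H]([C@@]1(C)C(=O)CS(=O)(=O)c1ccccc1)[C@@H](O)[C@@]1([C@@H](C)C(=O)OC(C)(C)C)O[C@@H]1COCc1ccccc1 | intermediate
20 | hydroxy-γ-lactone (C7–O–C19) with free C8 and C9 hydroxyls, C6 benzyl ether, C11 ketone; C7, C8, C9, C17 as in 32 | CC(C)(C)[Si](C)(C)O[C@H]1CCC(=O)[C@@H]([C@@]1(C)C(=O)CS(=O)(=O)c1ccccc1)[C@@H](O)[C@@]1(O)[C@H](COCc2ccccc2)OC(=O)[C@@H]1C | intermediate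
21 | C8,C9-bis(triethylsilyl) ether of 20 | CC(C)(C)[Si](C)(C)O[C@H]1CCC(=O)[C@@H]([C@@]1(C)C(=O)CS(=O)(=O)c1ccccc1)[C@@H](O[Si](CC)(CC)CC)[C@@]1(O[Si](CC)(CC)CC)[C@H](COCc2ccccc2)OC(=O)[C@@H]1C | intermediate
22 | C11 exocyclic methylene compound (C11=C20) | CC(C)(C)[Si](C)(C)O[C@H]1CCC(=C)[C@@H]([C@@]1(C)C(=O)CS(=O)(=O)c1ccccc1)[C@@H](O[Si](CC)(CC)CC)[C@@]1(O[Si](CC)(CC)CC)[C@H](COCc2ccccc2)OC(=O)[C@@H]1C | intermediate
23 | C11–C20 spiro-epoxide (C11 as in 32) | CC(C)(C)[Si](C)(C)O[C@H]1CC[C@]2(CO2)[C@@H]([C@@]1(C)C(=O)CS(=O)(=O)c1ccccc1)[C@@H](O[Si](CC)(CC)CC)[C@@]1(O[Si](CC)(CC)CC)[C@H](COCc2ccccc2)OC(=O)[C@@H]1C | intermediate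
24 | C6 primary alcohol | CC(C)(C)[Si](C)(C)O[C@H]1CC[C@]2(CO2)[C@@H]([C@@]1(C)C(=O)CS(=O)(=O)c1ccccc1)[C@@H](O[Si](CC)(CC)CC)[C@@]1(O[Si](CC)(CC)CC)[C@H](CO)OC(=O)[C@@H]1C | intermediate
25 | C6 aldehyde | CC(C)(C)[Si](C)(C)O[C@H]1CC[C@]2(CO2)[C@@H]([C@@]1(C)C(=O)CS(=O)(=O)c1ccccc1)[C@@H](O[Si](CC)(CC)CC)[C@@]1(O[Si](CC)(CC)CC)[C@H](C=O)OC(=O)[C@@H]1C | intermediate
26 | C6 isopropenyl carbinol (C6 unassigned) | CC(C)(C)[Si](C)(C)O[C@H]1CC[C@]2(CO2)[C@@H]([C@@]1(C)C(=O)CS(=O)(=O)c1ccccc1)[C@@H](O[Si](CC)(CC)CC)[C@@]1(O[Si](CC)(CC)CC)[C@H](C(O)C(C)=C)OC(=O)[C@@H]1C | intermediate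
27 | C6 methyl carbonate of 26 | CC(C)(C)[Si](C)(C)O[C@H]1CC[C@]2(CO2)[C@@H]([C@@]1(C)C(=O)CS(=O)(=O)c1ccccc1)[C@@H](O[Si](CC)(CC)CC)[C@@]1(O[Si](CC)(CC)CC)[C@H](C(OC(=O)OC)C(C)=C)OC(=O)[C@@H]1C | intermediate
28 | ten-membered ring: C2 ketone, C3 phenylsulfonyl (C3 unassigned), 5Z olefin, 8,9-bis(triethylsilyl) ether, 14-TBS ether | CC(C)(C)[Si](C)(C)O[C@H]1CC[C@]2(CO2)[C@@H]2[C@@H](O[Si](CC)(CC)CC)[C@@]3(O[Si](CC)(CC)CC)[C@H](/C=C(/C)CC(S(=O)(=O)c4ccccc4)C(=O)[C@@]12C)OC(=O)[C@@H]3C | intermediate
29 | desulfonylated ten-membered C2 ketone | CC(C)(C)[Si](C)(C)O[C@H]1CC[C@]2(CO2)[C@@H]2[C@@H](O[Si](CC)(CC)CC)[C@@]3(O[Si](CC)(CC)CC)[C@H](/C=C(/C)CCC(=O)[C@@]12C)OC(=O)[C@@H]3C | intermediate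
30 | 8,9,14-trihydroxy C2 ketone | O[C@H]1CC[C@]2(CO2)[C@@H]2[C@@H](O)[C@@]3(O)[C@H](/C=C(/C)CCC(=O)[C@@]12C)OC(=O)[C@@H]3C | intermediate
31 | 2,8,9,14-tetraol | O[C@H]1CC[C@]2(CO2)[C@@H]2[C@@H](O)[C@@]3(O)[C@H](/C=C(/C)CC[C@@H](O)[C@@]12C)OC(=O)[C@@H]3C | intermediate
32 | target | CC(=O)O[C@H]1CC[C@]2(CO2)[C@@H]2[C@@H](OC(C)=O)[C@@]3(O)[C@H](/C=C(/C)CC[C@@H](OC(C)=O)[C@@]12C)OC(=O)[C@@H]3C | target

Total step count: 26. Longest linear sequence: 22 steps (steps 5–26, from 9); the enal branch is steps 1–4.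

Steps most likely to fail

Step 22. Ring closure may run through the syn π-allyl isomer (E olefin), at the internal terminus C6, at the enolate oxygen, or intermolecularly. The fallback fixes the olefin geometry before ring closure and sets out from aldehyde 25. Stork–Zhao olefination (ylide from (1-iodoethyl)triphenylphosphonium iodide and NaN(SiMe3)2, THF, −78 °C) should give the (Z)-vinyl iodide F1. Stille coupling with (tributylstannyl)methanol (Pd(PPh3)4, dioxane, 80 °C) replaces iodine by CH2OH with retention and gives the (Z)-allylic alcohol F2. Appel bromination (CBr4, PPh3, CH2Cl2, 0 °C) gives the (Z)-allylic bromide F3. Cs2CO3 in acetonitrile at high dilution then alkylates the sulfonyl ketone carbanion at C4 by SN2, again closing the ring through C3–C4, and the route is rejoined at 28.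

Step 11. Proton transfer from C17–H of 8 to the enolate, conjugate addition of the sulfonyl carbanion to the enone before the second deprotonation, or weak facial control may spoil the dianion aldol. The fallback masks the acidic site and sets out from enone 16. Et3N and TBSOTf (CH2Cl2, −78 °C) should silylate only the far more acidic sulfonyl ketone and give the silyl enol ether F4. The mono-enolate (LiN(iPr)2, 1.05 equiv, THF, −78 °C) then adds to 8 to give the aldol adduct F5. Dilute HCl in THF hydrolyses the enol ether and the route is rejoined at 17.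

Step 14. In strong acid, ionisation at the tertiary C8 (pinacol-type shift from C9 or capture by trifluoroacetate) or enolisation toward C10 may compete with lactonisation. The fallback reverses the order of events and sets out from allylic alcohol 18. Me3SiOTf and 2,6-lutidine (CH2Cl2, 0 °C; citric acid work-up) cleave the tert-butyl ester to the β,γ-unsaturated acid F6. Directed epoxidation of F6 (VO(acac)2, t-BuOOH) then lets the epoxy acid close to the γ-lactone at once under near-neutral conditions, and the route is rejoined at 20.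

Further compounds
F1 | step 22 | (Z)-vinyl iodide from 25 (C5 iodide cis to C7) | CC(C)(C)[Si](C)(C)O[C@H]1CC[C@]2(CO2)[C@@H]([C@@]1(C)C(=O)CS(=O)(=O)c1ccccc1)[C@@H](O[Si](CC)(CC)CC)[C@@]1(O[Si](CC)(CC)CC)[C@H](/C=C(/C)I)OC(=O)[C@@H]1C
F2 | step 22 | (Z)-allylic alcohol (C4 hydroxymethyl cis to C7) | CC(C)(C)[Si](C)(C)O[C@H]1CC[C@]2(CO2)[C@@H]([C@@]1(C)C(=O)CS(=O)(=O)c1ccccc1)[C@@H](O[Si](CC)(CC)CC)[C@@]1(O[Si](CC)(CC)CC)[C@H](/C=C(/C)CO)OC(=O)[C@@H]1C
F3 | step 22 | (Z)-allylic bromide | CC(C)(C)[Si](C)(C)O[C@H]1CC[C@]2(CO2)[C@@H]([C@@]1(C)C(=O)CS(=O)(=O)c1ccccc1)[C@@H](O[Si](CC)(CC)CC)[C@@]1(O[Si](CC)(CC)CC)[C@H](/C=C(/C)CBr)OC(=O)[C@@H]1C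
F4 | step 11 | TBS enol ether of the sulfonyl ketone of 16 | CC(C)(C)[Si](C)(C)O[C@H]1C=CC(=O)C[C@@]1(C)C(O[Si](C)(C)C(C)(C)C)=CS(=O)(=O)c1ccccc1
F5 | step 11 | aldol adduct of F4 and 8 | CC(C)(C)[Si](C)(C)O[C@H]1C=CC(=O)[C@@H]([C@@]1(C)C(O[Si](C)(C)C(C)(C)C)=CS(=O)(=O)c1ccccc1)[C@@H](O)/C(=C/COCc1ccccc1)[C@@H](C)C(=O)OC(C)(C)C
F6 | step 14 | β,γ-unsaturated carboxylic acid from 18 | CC(C)(C)[Si](C)(C)O[C@H]1CCC(=O)[C@@H]([C@@]1(C)C(=O)CS(=O)(=O)c1ccccc1)[C@@H](O)/C(=C/COCc1ccccc1)[C@@H](C)C(=O)O
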